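The route rests on cutting, in each of the two terminal 2-hydroxyphenyl rings, the bond from the ring carbon ortho to the phenolic oxygen to the methylene that joins it to C5 of the inner 2-hydroxybenzyl ring. Both such O–C(aryl)=C(aryl)–CH2 units are built in one operation by condensing two molecules each of phenol and phenylboronic acid with a dialdehyde, closing two 1,3,2-benzodioxaborin rings. Boron holds the phenol oxygen and the aldehyde oxygen, so the new C–C bond can only form ortho, and the tether is later cut reductively to CH2. The precursor is the (2S)-flavanone already bearing both inner arms at C6 and C8, each with a para-formyl group and an acetylated phenol.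

Key step: step 3

Remark on the chemistry: (2S)-pinostrobin is taken as the purchased natural enantiomer; step 3 creates two stereogenic benzylic carbons that are not controlled, so 8 (and any carbinol on a fallback path) is a diastereomer mixture drawn without configuration there, and both carbons are CH2 in the target.

Step 1
Reactants: 1 (2S)-pinostrobin; 2 4-hydroxy-3-(hydroxymethyl)benzaldehyde (two molecules react, one at C6 and one at C8)
Product: 3 (2S)-6,8-bis(5-formyl-2-hydroxybenzyl)-5-hydroxy-7-methoxyflavanone
Conditions: 2 (2.4 equiv), ZnCl2 (3 equiv), 1,4-dioxane, 90 °C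
Reagents that add atoms: 4-hydroxy-3-(hydroxymethyl)benzaldehyde (second molecule of 2), O=Cc1ccc(O)c(CO)c1
Why: Lewis-acid-mediated Friedel–Crafts benzylation through an o-quinone methide: Zn(II) chelated between the phenolic oxygen and the benzylic OH of 2 should ionise the C–OH bond, and the o-quinone methide should be captured by C6 and C8, the only free, doubly oxygen-flanked carbons of ring A, each arm being installed with loss of one water, while the formyl group keeps 2 and the product arms too electron-poor to compete as nucleophiles and the non-basic medium leaves C2 alone.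

Step 2
Reactants: 3 (2S)-6,8-bis(5-formyl-2-hydroxybenzyl)-5-hydroxy-7-methoxyflavanone
Product: 4 (2S)-6,8-bis(2-acetoxy-5-formylbenzyl)-5-hydroxy-7-methoxyflavanone
Conditions: Ac2O (2.2 equiv), pyridine (3 equiv), CH2Cl2, 0 °C
Reagents that add atoms: acetic anhydride, CC(=O)OC(C)=O
Why: Chemoselective O-acetylation: the two arm phenols, acidified by their para-formyl groups, should acylate rapidly, whereas the 5-OH is hydrogen-bonded to the C4 carbonyl and flanked by the C6 benzyl group and is expected to stay free with a slight excess of anhydride at 0 °C; the brief contact with pyridine is not expected to open the pyranone ring.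

Step 3
Reactants: 4 (2S)-6,8-bis(2-acetoxy-5-formylbenzyl)-5-hydroxy-7-methoxyflavanone; 5 phenol (two molecules react, one per formyl group); 6 phenylboronic acid (two molecules react, one per formyl group)
Product: 8 (2S)-6,8-bis[2-acetoxy-5-(2-phenyl-4H-1,3,2-benzodioxaborin-4-yl)benzyl]-5-hydroxy-7-methoxyflavanone (diastereomer mixture at both dioxaborin C4 atoms), via phenyl hydrogen phenylboronate 7 (not isolated)
Conditions: 5 (5 equiv), 6 (3 equiv), EtCO2H (0.3 equiv), toluene, reflux, Dean–Stark
Reagents that add atoms: phenol (second molecule of 5), Oc1ccccc1; phenylboronic acid (second molecule of 6), OB(O)c1ccccc1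
Why: Phenylboronic-acid-templated ortho-hydroxyalkylation, run twice on one substrate so that two molecules of 5 and two of 6 are incorporated and four of water are removed: 5 and 6 esterify to the phenoxyboronate 7, whose Lewis-acidic boron binds a formyl oxygen of 4 so that the carbonyl carbon is delivered through a six-membered cyclic transition state to the ortho carbon of the boron-bound phenoxide, after which the ring rearomatises. Each 1,3,2-dioxaborin ring is then completed by B–O ester formation between the new benzylic hydroxyl and boron with loss of water, a six-membered closure by condensation at trigonal boron that is driven by azeotropic water removal. The closest known reaction type is the ortho-specific condensation of phenols with aromatic aldehydes and phenylboronic acid to 2,4-diaryl-4H-1,3,2-benzodioxaborins. The two new benzylic stereocentres (C4 of each dioxaborin) are remote from C2 and have no controlling element, so 8 is expected as a diastereomer mixture, which is harmless because both carbons become CH2 in step 4. The step needs ortho rather than para attack on phenol, secured by the boron tether, and reaction of external phenol rather than a phenol of the substrate, secured because the arm phenols are acetylated, the 5-OH has no free ortho carbon and phenol is in excess. The chelated C4 ketone is far less electrophilic than the formyl groups, and the weakly acidic medium should not disturb C2.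

Step 4
Reactants: 8 (2S)-6,8-bis[2-acetoxy-5-(2-phenyl-4H-1,3,2-benzodioxaborin-4-yl)benzyl]-5-hydroxy-7-methoxyflavanone
Product: 10 (2S)-6,8-bis[2-acetoxy-5-(2-hydroxybenzyl)benzyl]-5-hydroxy-7-methoxyflavanone, via bis(aryl hydrogen phenylboronate) 9 (not isolated)
Conditions: Et3SiH (3 equiv), TFA (6 equiv), CH2Cl2, 0 °C; then H2O, rt
Reagents that add atoms: none
Why: Ionic hydrogenation: TFA should ionise each doubly benzylic C4–O3 bond of the dioxaborin to a diarylmethyl cation (an o-quinone methide stabilised by the ortho oxygen), triethylsilane should transfer hydride to give the CH2 group and erase both transient stereocentres, and the remaining aryl boronate half-esters 9 should hydrolyse on aqueous work-up; the chelated, donor-rich C4 carbonyl, the aryl acetates and the C2–O1 bond ionise far less readily and should survive at 0 °C with a small excess of silane.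

Step 5
Reactants: 10 (2S)-6,8-bis[2-acetoxy-5-(2-hydroxybenzyl)benzyl]-5-hydroxy-7-methoxyflavanone
Product: 11 5''-(2''''-hydroxybenzyl)uvarinol, (2S)-5-hydroxy-6,8-bis[2-hydroxy-5-(2-hydroxybenzyl)benzyl]-7-methoxyflavanone
Conditions: HCl (1.25 M in MeOH), rt
Reagents that add atoms: none
Why: Acid-catalysed transesterification of the two aryl acetates with methanol, chosen over basic hydrolysis because base would open the flavanone to its chalcone and racemise C2, whereas dilute methanolic HCl at room temperature should leave C2, the methyl ether and the diarylmethane links untouched.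

Compound list
1 | (2S)-pinostrobin, (2S)-5-hydroxy-7-methoxy-2-phenylchroman-4-one | COc1cc(O)c2c(c1)O[C@H](c1ccccc1)CC2=O | starting material
2 | 4-hydroxy-3-(hydroxymethyl)benzaldehyde | O=Cc1ccc(O)c(CO)c1 | starting material
3 | (2S)-6,8-bis(5-formyl-2-hydroxybenzyl)-5-hydroxy-7-methoxyflavanone | COc1c(Cc2cc(C=O)ccc2O)c(O)c2c(c1Cc1cc(C=O)ccc1O)O[C@H](c1ccccc1)CC2=O | intermediate
4 | (2S)-6,8-bis(2-acetoxy-5-formylbenzyl)-5-hydroxy-7-methoxyflavanone | COc1c(Cc2cc(C=O)ccc2OC(C)=O)c(O)c2c(c1Cc1cc(C=O)ccc1OC(C)=O)O[C@H](c1ccccc1)CC2=O | intermediate
5 | phenol | Oc1ccccc1 | starting material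
6 | phenylboronic acid | OB(O)c1ccccc1 | starting material
7 | phenyl hydrogen phenylboronate | OB(Oc1ccccc1)c1ccccc1 | intermediate
8 | (2S)-6,8-bis[2-acetoxy-5-(2-phenyl-4H-1,3,2-benzodioxaborin-4-yl)benzyl]-5-hydroxy-7-methoxyflavanone, diastereomer mixture at both dioxaborin C4 atoms | COc1c(Cc2cc(C3OB(c4ccccc4)Oc4ccccc34)ccc2OC(C)=O)c(O)c2c(c1Cc1cc(C3OB(c4ccccc4)Oc4ccccc34)ccc1OC(C)=O)O[C@H](c1ccccc1)CC2=O | intermediate
9 | (2S)-6,8-bis[2-acetoxy-5-(2-{[hydroxy(phenyl)boranyl]oxy}benzyl)benzyl]-5-hydroxy-7-methoxyflavanone | COc1c(Cc2cc(Cc3ccccc3OB(O)c3ccccc3)ccc2OC(C)=O)c(O)c2c(c1Cc1cc(Cc3ccccc3OB(O)c3ccccc3)ccc1OC(C)=O)O[C@H](c1ccccc1)CC2=O | intermediate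
10 | (2S)-6,8-bis[2-acetoxy-5-(2-hydroxybenzyl)benzyl]-5-hydroxy-7-methoxyflavanone | COc1c(Cc2cc(Cc3ccccc3O)ccc2OC(C)=O)c(O)c2c(c1Cc1cc(Cc3ccccc3O)ccc1OC(C)=O)O[C@H](c1ccccc1)CC2=O | intermediate
11 | 5''-(2''''-hydroxybenzyl)uvarinol, (2S)-5-hydroxy-6,8-bis[2-hydroxy-5-(2-hydroxybenzyl)benzyl]-7-methoxyflavanone | COc1c(Cc2cc(Cc3ccccc3O)ccc2O)c(O)c2c(c1Cc1cc(Cc3ccccc3O)ccc1O)O[C@H](c1ccccc1)CC2=O | target

Total step count: 5.
Longest linear sequence: 5 steps (1 → 3 → 4 → 8 → 10 → 11).

Steps most likely to fail

Step 3. The boron template may be sequestered by the 5-OH/C4=O chelate, the second formyl group may condense incompletely, or prolonged heating with excess phenol may transfer the acetyl groups, so that the double ortho-selective C–C bond formation stalls or cross-links. The fallback sets out from 4 and fixes the ortho regiochemistry in the nucleophile through a C–B bond instead of a template. Base-free rhodium-catalysed 1,2-addition of 2-(benzyloxy)phenylboronic acid to both formyl groups (Rh(acac)(CO)2, dppf, DME/H2O, 80 °C) should give (2S)-6,8-bis{2-acetoxy-5-[(2-benzyloxyphenyl)(hydroxy)methyl]benzyl}-5-hydroxy-7-methoxyflavanone F1 as a carbinol epimer mixture. Hydrogenolysis (H2, Pd/C, EtOAc/AcOH, rt) should then remove both benzyl ethers and both diarylcarbinol hydroxyls in one operation, and the route is rejoined at 10.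

Step 1. The electron-poor benzylic alcohol may ionise slowly, and forcing conditions could let the formyl groups condense with ring A, leave the second benzylation incomplete, or epimerise C2 through reversible opening of the pyranone ring. The fallback sets out from 1 and carries the formyl group as a halogen. The same ZnCl2/dioxane benzylation with 2-(hydroxymethyl)-4-iodophenol, a more easily ionised carbonyl-free salicyl alcohol, should give (2S)-6,8-bis(2-hydroxy-5-iodobenzyl)-5-hydroxy-7-methoxyflavanone F2. Acetylation (Ac2O, pyridine, CH2Cl2, 0 °C) should give (2S)-6,8-bis(2-acetoxy-5-iodobenzyl)-5-hydroxy-7-methoxyflavanone F3. Neutral palladium-catalysed reductive carbonylation (Pd(PPh3)4, CO, slow addition of Bu3SnH, toluene, 50 °C) should convert both aryl iodides into formyl groups, and the route is rejoined at 4.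

Step 4. Hydride transfer to the C4 carbonyl may compete with ionisation of the boron-bound benzylic C–O bonds, or ionisation may remain incomplete, giving over-reduced or partly opened material. The fallback sets out from 8 and separates boron removal from deoxygenation. Transesterification with 2,2-dimethylpropane-1,3-diol (THF, rt) should release (2S)-6,8-bis{2-acetoxy-5-[hydroxy(2-hydroxyphenyl)methyl]benzyl}-5-hydroxy-7-methoxyflavanone F4. Heterogeneous hydrogenolysis of the two diarylcarbinols (H2, Pd/C, EtOAc/AcOH, rt), conditions under which flavanone carbonyls are normally retained, should then give the methylene groups, and the route is rejoined at 10.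

Further compounds
F1 | step 3 | (2S)-6,8-bis{2-acetoxy-5-[(2-benzyloxyphenyl)(hydroxy)methyl]benzyl}-5-hydroxy-7-methoxyflavanone | COc1c(Cc2cc(C(O)c3ccccc3OCc3ccccc3)ccc2OC(C)=O)c(O)c2c(c1Cc1cc(C(O)c3ccccc3OCc3ccccc3)ccc1OC(C)=O)O[C@H](c1ccccc1)CC2=O
F2 | step 1 | (2S)-6,8-bis(2-hydroxy-5-iodobenzyl)-5-hydroxy-7-methoxyflavanone | COc1c(Cc2cc(I)ccc2O)c(O)c2c(c1Cc1cc(I)ccc1O)O[C@H](c1ccccc1)CC2=O
F3 | step 1 | (2S)-6,8-bis(2-acetoxy-5-iodobenzyl)-5-hydroxy-7-methoxyflavanone | COc1c(Cc2cc(I)ccc2OC(C)=O)c(O)c2c(c1Cc1cc(I)ccc1OC(C)=O)O[C@H](c1ccccc1)CC2=O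
F4 | step 4 | (2S)-6,8-bis{2-acetoxy-5-[hydroxy(2-hydroxyphenyl)methyl]benzyl}-5-hydroxy-7-methoxyflavanone | COc1c(Cc2cc(C(O)c3ccccc3O)ccc2OC(C)=O)c(O)c2c(c1Cc1cc(C(O)c3ccccc3O)ccc1OC(C)=O)O[C@H](c1ccccc1)CC2=O
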